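**Retrosynthetic overview**

- Larreantin is unmasked from its di-O-benzyl ether, which comes from a racemic trans-7,8-dihydronaphthalene-1,4-diol by two mild oxidations with a tautomerisation between them.
- Key disconnection: the bonds C6–C7 and C8–C8a of the benzenoid ring, made by an inverse-demand [4+2] cycloaddition of a 2-methoxy-5-[(E)-3-arylprop-1-enyl]-1,4-benzoquinone (diene C8a=C4a–C5=C6) with O-benzyl (E)-isoeugenol (dienophile).
- The three oxygenated arene rings are bought. The quinone ring is unmasked by oxidative demethylation after a Suzuki union of 1-bromo-2,4,5-trimethoxybenzene with an (E)-alkenyl boronate made by cross metathesis of O-benzyl eugenol. The benzenoid ring C4a–C5–C6–C7–C8–C8a is closed last and then aromatised.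
- Feature carrying the strategy: the edge C5–C6(CH2Ar)–C7(CH3)–C8(Ar) of the benzenoid ring. It divides into a quinone-bound CH=CH–CH2Ar unit (C5, C6, benzyl carbon) and the ArCH=CH–CH3 unit of isoeugenol (C8, C7, methyl). The C2 methoxy group damps the C4 carbonyl, so the C1 carbonyl alone directs the union.

Key step: step 6

Remark on the chemistry: larreantin has no stereocentre and its C8 aryl axis carries no assigned configuration. The sp3 centres that appear on the way are formed racemically, are drawn as one enantiomer, and are erased on aromatisation.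

**Route**

Step 1
Reactants: 1 eugenol
Product: 2 O-benzyl eugenol (4-allyl-1-benzyloxy-2-methoxybenzene)
Conditions: BnBr (1.2 equiv), K2CO3 (2 equiv), acetone, reflux
Reagents that add atoms: benzyl bromide, BrCc1ccccc1
Why: Williamson ether synthesis on the phenoxide should proceed cleanly and masks the phenol against the oxidants used later.

Step 2
Reactants: 2 O-benzyl eugenol; 3 vinylboronic acid pinacol ester
Product: 4 (E)-2-[3-(4-benzyloxy-3-methoxyphenyl)prop-1-en-1-yl]-4,4,5,5-tetramethyl-1,3,2-dioxaborolane
Conditions: second-generation Hoveyda–Grubbs catalyst (H2IMes)Cl2Ru=CH(C6H4-2-OiPr) (5 mol %), 1,4-benzoquinone (10 mol %), twofold excess of the vinyl boronate, CH2Cl2, 40 °C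
Reagents that add atoms: none
Why: Olefin cross metathesis of a terminal alkene with a vinyl pinacol boronate should give the E-alkenyl boronate with loss of ethylene, and the benzoquinone additive intercepts ruthenium hydrides that would otherwise move the allyl double bond into conjugation.

Step 3
Reactants: 4 (E)-alkenyl boronate; 5 1-bromo-2,4,5-trimethoxybenzene
Product: 6 (E)-1-[3-(4-benzyloxy-3-methoxyphenyl)prop-1-en-1-yl]-2,4,5-trimethoxybenzene
Conditions: Pd(dppf)Cl2 (5 mol %), K3PO4 (3 equiv), THF/H2O (5:1), 60 °C
Reagents that add atoms: none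
Why: Suzuki–Miyaura coupling transfers the alkenyl group with retention of E geometry and places the double bond unambiguously next to the trimethoxyphenyl ring, and the mild phosphate base should leave the doubly activated CH2 untouched.

Step 4
Reactants: 7 (E)-isoeugenol
Product: 8 O-benzyl (E)-isoeugenol (1-benzyloxy-2-methoxy-4-[(E)-prop-1-enyl]benzene)
Conditions: BnBr (1.2 equiv), K2CO3 (2 equiv), acetone, reflux
Reagents that add atoms: benzyl bromide, BrCc1ccccc1
Why: Williamson ether synthesis should give the protected dienophile without touching the E-propenyl group.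

Step 5
Reactants: 6 (E)-1-(2,4,5-trimethoxyphenyl)-3-arylpropene
Product: 9 2-methoxy-5-[(E)-3-(4-benzyloxy-3-methoxyphenyl)prop-1-en-1-yl]-1,4-benzoquinone
Conditions: (NH4)2Ce(NO3)6 (2.3 equiv), MeCN/H2O (2:1), 0 °C, 15 min; neutral aqueous work-up without base, cold concentration, used at once
Reagents that add atoms: water, O
Why: Oxidative demethylation by (NH4)2Ce(NO3)6 should convert the para-dimethoxy pair of the most easily oxidised ring into the quinone, with water supplying the carbonyl oxygens, while the less electron-rich guaiacyl benzyl ether ring and the alkene survive the short cold exposure.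

Step 6
Reactants: 9 vinylquinone; 8 O-benzyl (E)-isoeugenol
Product: 11 racemic trans-8-(4-benzyloxy-3-methoxyphenyl)-6-(4-benzyloxy-3-methoxybenzyl)-2-methoxy-7-methyl-7,8-dihydronaphthalene-1,4-diol, via isoquinone methide cycloadduct 10 (not isolated)
Conditions: fivefold excess of the dienophile, toluene (about one molar in the quinone), 25 to 40 °C, dark, Ar, base-free work-up
Reagents that add atoms: none
Why: The cross-conjugated vinylquinone 9 serves as an electron-poor diene (C8a=C4a–C5=C6 in the numbering of the naphthoquinone to be formed) and the electron-rich propenylarene 8 as dienophile in an inverse-electron-demand, concerted but strongly asynchronous [4+2] cycloaddition, in which the CH(CH3) carbon of 8 bonds to C6 ahead of capture of the developing para-alkoxybenzylic cation by C8a. The reaction type is the known Diels–Alder reaction of vinylquinones with electron-rich alkenes such as styrenes and enol ethers, whose isoquinone methide adducts tautomerise to hydroquinones, and its polarity matches the Lewis-acid-promoted additions of propenylbenzenes to 2-methoxy-1,4-benzoquinones. The only ring closed is the carbocycle C4a–C5–C6–C7–C8–C8a, formed by intermolecular [4+2] annulation through the bonds C6–C7 and C8–C8a, six-membered closure at carbon being favoured over a cyclobutane at C5 or an eight-membered ring at oxygen. C7 and C8 are set trans (racemic) by suprafacial addition across the E double bond of 8, whereas the C6 and C8a centres of 10 vanish when their hydrogens shift to the carbonyl oxygens to give the aromatic hydroquinone 11, so the equation is a pure addition of 8 to 9. The regiochemistry needed, aryl-bearing carbon on C8a beside the C1 carbonyl, is secured by the C2 methoxy group, which turns the C4 carbonyl into a poorly accepting vinylogous ester so that the C1 carbonyl polarises the diene toward C6. Excess 8, high concentration, absence of base and freshly made 9 should hold back diene dimerisation, chromene formation and redox exchange, and a chelating Lewis acid such as TiCl2(OiPr)2 at −78 °C in CH2Cl2 stays in reserve as an accelerant.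

Step 7
Reactants: 11 racemic trans-7,8-dihydronaphthalene-1,4-diol
Product: 12 racemic trans-8-(4-benzyloxy-3-methoxyphenyl)-6-(4-benzyloxy-3-methoxybenzyl)-2-methoxy-7-methyl-7,8-dihydronaphthalene-1,4-dione
Conditions: Ag2O (3 equiv), Na2SO4, Et2O/CH2Cl2, 23 °C, dark
Reagents that add atoms: none
Why: Hydroquinone-to-quinone oxidation with Ag2O is a mild two-electron process that should spare the diarylmethane CH2 and the benzyl ethers, and any 12 already formed by redox exchange in step 6 converges here.

Step 8
Reactants: 12 racemic trans-7,8-dihydronaphthalene-1,4-dione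
Product: 14 di-O-benzyl larreantin (8-(4-benzyloxy-3-methoxyphenyl)-6-(4-benzyloxy-3-methoxybenzyl)-2-methoxy-7-methylnaphthalene-1,4-dione), via naphthalene-1,4-diol 13 (not isolated)
Conditions: Et3N (0.3 equiv), CH2Cl2, 23 °C, Ar; then Ag2O (3 equiv), 23 °C
Reagents that add atoms: none
Why: Amine-mediated prototropic tautomerisation moves the C8 and C7 hydrogens onto the quinone oxygens (vinylogous enolisation driven by aromatisation, erasing both stereocentres) to give naphthalenediol 13, which Ag2O should oxidise to the naphthoquinone.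

Step 9
Reactants: 14 di-O-benzyl larreantin
Product: 16 larreantin, via leuco-larreantin 15 (not isolated)
Conditions: H2 (1 atm), Pd/C (10 wt % Pd), EtOAc/MeOH, 23 °C; filtration, then stirring of the filtrate under air
Reagents that add atoms: none
Why: Catalytic hydrogenolysis should cleave both aryl benzyl ethers while reducing the quinone to the naphthalenediol 15, which autoxidises back to the 2-methoxy-1,4-naphthoquinone in air without affecting the guaiacyl phenols.

**Compound list**

1 | eugenol (4-allyl-2-methoxyphenol) | C=CCc1ccc(O)c(OC)c1 | starting material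
2 | O-benzyl eugenol (4-allyl-1-benzyloxy-2-methoxybenzene) | C=CCc1ccc(OCc2ccccc2)c(OC)c1 | intermediate
3 | vinylboronic acid pinacol ester | C=CB1OC(C)(C)C(C)(C)O1 | starting material
4 | (E)-2-[3-(4-benzyloxy-3-methoxyphenyl)prop-1-en-1-yl]-4,4,5,5-tetramethyl-1,3,2-dioxaborolane | COc1cc(C/C=C/B2OC(C)(C)C(C)(C)O2)ccc1OCc1ccccc1 | intermediate
5 | 1-bromo-2,4,5-trimethoxybenzene | COc1cc(OC)c(OC)cc1Br | starting material
6 | (E)-1-[3-(4-benzyloxy-3-methoxyphenyl)prop-1-en-1-yl]-2,4,5-trimethoxybenzene | COc1cc(OC)c(OC)cc1/C=C/Cc1ccc(OCc2ccccc2)c(OC)c1 | intermediate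
7 | (E)-isoeugenol | C/C=C/c1ccc(O)c(OC)c1 | starting material
8 | O-benzyl (E)-isoeugenol | C/C=C/c1ccc(OCc2ccccc2)c(OC)c1 | intermediate
9 | 2-methoxy-5-[(E)-3-(4-benzyloxy-3-methoxyphenyl)prop-1-en-1-yl]-1,4-benzoquinone | COC1=CC(=O)C(/C=C/Cc2ccc(OCc3ccccc3)c(OC)c2)=CC1=O | intermediate
10 | racemic isoquinone methide cycloadduct, 8-(4-benzyloxy-3-methoxyphenyl)-6-(4-benzyloxy-3-methoxybenzyl)-2-methoxy-7-methyl-6,7,8,8a-tetrahydronaphthalene-1,4-dione, 7-methyl trans to 8-aryl, 8-aryl cis to the 6-benzyl group and trans to H-8a (aryl-endo adduct) | COC1=CC(=O)C2=C[C@H](Cc3ccc(OCc4ccccc4)c(OC)c3)[C@@H](C)[C@H](c3ccc(OCc4ccccc4)c(OC)c3)[C@@H]2C1=O | intermediate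
11 | racemic trans-8-(4-benzyloxy-3-methoxyphenyl)-6-(4-benzyloxy-3-methoxybenzyl)-2-methoxy-7-methyl-7,8-dihydronaphthalene-1,4-diol | COc1cc(O)c2c(c1O)[C@@H](c1ccc(OCc3ccccc3)c(OC)c1)[C@H](C)C(Cc1ccc(OCc3ccccc3)c(OC)c1)=C2 | intermediate
12 | racemic trans-8-(4-benzyloxy-3-methoxyphenyl)-6-(4-benzyloxy-3-methoxybenzyl)-2-methoxy-7-methyl-7,8-dihydronaphthalene-1,4-dione | COC1=CC(=O)C2=C(C1=O)[C@@H](c1ccc(OCc3ccccc3)c(OC)c1)[C@H](C)C(Cc1ccc(OCc3ccccc3)c(OC)c1)=C2 | intermediate
13 | 8-(4-benzyloxy-3-methoxyphenyl)-6-(4-benzyloxy-3-methoxybenzyl)-2-methoxy-7-methylnaphthalene-1,4-diol | COc1cc(O)c2cc(Cc3ccc(OCc4ccccc4)c(OC)c3)c(C)c(-c3ccc(OCc4ccccc4)c(OC)c3)c2c1O | intermediate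
14 | di-O-benzyl larreantin | COC1=CC(=O)c2cc(Cc3ccc(OCc4ccccc4)c(OC)c3)c(C)c(-c3ccc(OCc4ccccc4)c(OC)c3)c2C1=O | intermediate
15 | leuco-larreantin, 8-(4-hydroxy-3-methoxyphenyl)-6-(4-hydroxy-3-methoxybenzyl)-2-methoxy-7-methylnaphthalene-1,4-diol | COc1cc(O)c2cc(Cc3ccc(O)c(OC)c3)c(C)c(-c3ccc(O)c(OC)c3)c2c1O | intermediate
16 | larreantin | COC1=CC(=O)c2cc(Cc3ccc(O)c(OC)c3)c(C)c(-c3ccc(O)c(OC)c3)c2C1=O | target

**Step count and risks**

Total step count: 9. Longest linear sequence: 8 steps (steps 1, 2, 3, 5, 6, 7, 8, 9).

Steps most likely to fail: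

1. Step 6. The cycloaddition between a diene substituted at its terminus and a 1,2-disubstituted styrene may be slow enough for dimerisation of the diene, its tautomerisation to a 2H-chromene and redox exchange with the product to outrun it. The fallback raises the nucleophilicity of the dienophile and lets aromatisation occur by elimination instead of oxidation. It sets out from vinylquinone 9. Bought 1-(4-hydroxy-3-methoxyphenyl)propan-1-one F1 is benzylated (BnBr, K2CO3, acetone) to 1-(4-benzyloxy-3-methoxyphenyl)propan-1-one F2. F2 is converted with TBSOTf and Et3N in CH2Cl2 at 0 °C into (Z)-1-(4-benzyloxy-3-methoxyphenyl)-1-(tert-butyldimethylsilyloxy)prop-1-ene F3. This silyl enol ether belongs to the alkene class for which the vinylquinone Diels–Alder reaction is best established, and with 9 in toluene at 25 °C it should give, after tautomerisation, racemic 8-(4-benzyloxy-3-methoxyphenyl)-6-(4-benzyloxy-3-methoxybenzyl)-8-(tert-butyldimethylsilyloxy)-2-methoxy-7-methyl-7,8-dihydronaphthalene-1,4-diol F4. Catalytic camphorsulfonic acid in CH2Cl2 should then expel the silanol from the doubly benzylic C8 with the C7 hydrogen to give naphthalene-1,4-diol 13. There the fallback rejoins the route, and the Ag2O oxidation of step 8 gives 14.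

2. Step 5. Single-electron oxidation may spill over onto the styrene double bond or the guaiacyl benzyl ether ring, and the vinylquinone may decompose during isolation. The fallback avoids a strong one-electron oxidant and sets out from boronate 4. Suzuki–Miyaura coupling of 4 with bought 2-bromo-4,5-dimethoxyphenol F5 (Pd(dppf)Cl2, K3PO4, THF/H2O, 60 °C) should give 2-[(E)-3-(4-benzyloxy-3-methoxyphenyl)prop-1-en-1-yl]-4,5-dimethoxyphenol F6. The para-methoxyphenol unit of F6 is then oxidised with PhI(OAc)2 in MeCN/H2O at 0 °C, losing methanol, to give vinylquinone 9, where the route is rejoined.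

3. Step 2. The allyl double bond may migrate into conjugation before metathesis, giving a truncated styrenyl boronate, and homodimerisation may consume the allylarene. The fallback builds the alkenyl boronate by carbonyl olefination and sets out from O-benzyl eugenol 2. Oxidative cleavage (K2OsO4·2H2O cat., NaIO4, 2,6-lutidine, dioxane/H2O) gives (4-benzyloxy-3-methoxyphenyl)acetaldehyde F7. A Takai-type olefination with Cl2CHBpin, CrCl2 and LiI in THF at 23 °C, which is non-basic and E-selective, then gives boronate 4, where the route is rejoined.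

**Further compounds**

F1 | step 6 | 1-(4-hydroxy-3-methoxyphenyl)propan-1-one | CCC(=O)c1ccc(O)c(OC)c1
F2 | step 6 | 1-(4-benzyloxy-3-methoxyphenyl)propan-1-one | CCC(=O)c1ccc(OCc2ccccc2)c(OC)c1
F3 | step 6 | (Z)-1-(4-benzyloxy-3-methoxyphenyl)-1-(tert-butyldimethylsilyloxy)prop-1-ene | C/C=C(\O[Si](C)(C)C(C)(C)C)c1ccc(OCc2ccccc2)c(OC)c1
F4 | step 6 | racemic 8-(4-benzyloxy-3-methoxyphenyl)-6-(4-benzyloxy-3-methoxybenzyl)-8-(tert-butyldimethylsilyloxy)-2-methoxy-7-methyl-7,8-dihydronaphthalene-1,4-diol, silyloxy cis to methyl | COc1cc(O)c2c(c1O)[C@@](O[Si](C)(C)C(C)(C)C)(c1ccc(OCc3ccccc3)c(OC)c1)[C@H](C)C(Cc1ccc(OCc3ccccc3)c(OC)c1)=C2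
F5 | step 5 | 2-bromo-4,5-dimethoxyphenol | COc1cc(O)c(Br)cc1OC
F6 | step 5 | 2-[(E)-3-(4-benzyloxy-3-methoxyphenyl)prop-1-en-1-yl]-4,5-dimethoxyphenol | COc1cc(O)c(/C=C/Cc2ccc(OCc3ccccc3)c(OC)c2)cc1OC
F7 | step 2 | (4-benzyloxy-3-methoxyphenyl)acetaldehyde | O=CCc1ccc(OCc2ccccc2)c(OC)c1
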